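Count what has not yet become target: in a reckoning with partner held at its charge, that share shrinks by a factor in each stretch of time, and factors multiply across a change of temperature.

| setting | Friday's | Sunday's | epsilon | eta |
|---|---|---|---|---|
| starting material | 0.40 M | 0.40 M | 0.40 M | 0.40 M |
| partner | 0.19 M | 0.40 M | 0.360 M | 0.500 M |
| temperature | 0 °C | 15 °C |  |  |
| remark | run made earlier | run made earlier | at 25 °C until 50 s, from then on at 5 °C | at 5 °C throughout |
| time |  |  | 2.5 min | 2.5 min |

Friday's run (percent of the starting material charged)

| time / min | target / % |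
|---|---|
| 0.500 | 0.3 |
| 0.667 | 0.3 |
| 1.00 | 0.7 |
| 2.50 | 1.5 |
| 5.00 | 4.9 |

Sunday's run (percent of the starting material charged)

| time / s | target / % |
|---|---|
| 15.0 | 1.3 |
| 20.0 | 2.2 |
| 30.0 | 3.4 |
| 60.0 | 7.2 |
| 120 | 12.5 |

(scatter of a reading: 0.3 percentage points)

1. the winner by amount of target, in percent of the starting material charged; "neither" if no more than 2 percentage points parts them (epsilon / eta / neither)
2. how much target is there at the end, in percent of the starting material charged: epsilon
3. how much target is there at the end, in percent of the starting material charged: eta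

My reckoning takes target as made at k[starting material][partner], with the order in partner assumed. Call f the share of the starting material not yet target, and read k from each run's last reading. Sunday's charges are equal; in this reckoning Friday's target takes 10.3 % of that run's partner charge, so partner is held constant there:

Sunday's, 15 °C: k = (1/f − 1)/([partner]t) = 0.00298 M⁻¹ s⁻¹

Friday's, 0 °C: k = ln(1/f)/([partner]t) = 8.81 × 10⁻⁴ M⁻¹ s⁻¹

These readings give a factor of 3.38 between the two temperatures. Spreading its logarithm evenly over the degrees gives:

k at 25 °C = 0.00670 M⁻¹ s⁻¹; k at 5 °C = 0.00132 M⁻¹ s⁻¹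

As a simplification of my own, with partner held at its charge, the ladder of halving times of f, fastest first, is:

epsilon at 25 °C: 4.79 min

eta at 5 °C: 17.5 min

epsilon at 5 °C: 24.3 min

The rung at 25 °C is the shortest and still longer than the 2.5 min of the run, so in this reckoning f does not halve in either flask. Adding k[partner]t over the stretches gives:

epsilon: 0.168, so target 15.5 %

eta: 0.0992, so target 9.44 %

Each sum is the clock number, the exponent of f. Epsilon's 50 s at 25 °C supply 71.7 % of its reckoned clock number, which puts it ahead of eta in this reckoning.

The forecast names epsilon, with 14.5 % for epsilon and 8.5 % for eta, and says of its rate law: “the two runs can't separate the partner order from temperature, so this is an assumption”. My two figures stand higher than its figures , with the same winner.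

    target ⇌ isomer of the product B (K = 0.842, k = 0.00235 s⁻¹, Ea = 93.0 kJ mol⁻¹, ΔH = −26.0 kJ mol⁻¹)
    tautomer → decomposed reagent (k = 0.00209 s⁻¹, Ea = 86.0 kJ mol⁻¹)
    starting material + partner → isomer of the product A (k = 0.0454 M⁻¹ s⁻¹, Ea = 68.0 kJ mol⁻¹)
    partner + tautomer → target (k = 0.170 M⁻¹ s⁻¹, Ea = 58.0 kJ mol⁻¹)
    starting material ⇌ tautomer (K = 0.106, k = 0.0195 s⁻¹, Ea = 89.0 kJ mol⁻¹, ΔH = −29.0 kJ mol⁻¹)
    (constants at 25 °C)

Epsilon ends at 12.3 % and eta at 7.71 %, so epsilon wins, as forecast. Epsilon still holds 39.3 % as starting material and 41.7 % as isomer of the product A, so f counts target and is not the starting material left. Read back from the result, epsilon's clock number is 0.131, less than the reckoned 0.168.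

Take the neighbour like epsilon with 0.14 M of partner. Scaling the reckoned clock number with partner gives 0.0654, so target 6.33 %. That flask gives 6.07 %.

The numbers in the tables are simulated for an exercise, and the scatter is random.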